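**Retrosynthetic overview**
1. Remove the C-8 tiglate, take the C-8 carbinol back to a ketone and C-1 OMe back to OH. This gives a macrocyclic 8-oxo hemiketal with all skeletal carbons in place.
2. Open the ten-membered ring at C-5=C-6: a C-5 aldehyde condenses onto butenolide C-6 in a ring-closing vinylogous aldol condensation. The 1,4-oxide (THF) ring is the hemiketal of C-4 OH on the C-1 ketone, and it templates this closure.
3. Cut C-8–C-9. This bond comes from a light-driven (decatungstate HAT) acyl-radical addition of a 4-formylbutenolide to an isopropenyl ketone, which joins the two halves as a 1,4-diketone.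
4. The isopropenyl ketone is (R)-linalool after photooxygenation; linalool supplies the C-4 stereocentre and nine skeletal carbons. The formylbutenolide comes from 2-butyne-1,4-diol, vinylMgCl and CO2.
5. Ring order: butenolide first, then THF hemiketal and carbocycle together, then the ketal is locked. Stereo relay: C-4 (bought) → C-1 (bridge) → C-10 (equilibration) → C-8 (hydride delivery).

Assumption: germacrane atom labels are used (C-1 ketal carbon, C-4 O-bearing quaternary carbon, C-8 tiglate carbinol, C-10 CHMe, C-12 lactone C=O, C-13 CH2OAc). One-pot sequences count as one step, and bulk reagents (O2, O3, Ac2O, MeOH) are given by SMILES but not numbered.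

**Step 1**
Reactants: 1, (R)-(−)-linalool
Product: 2, (R)-6-hydroxy-2,6-dimethylocta-1,7-dien-3-one (equilibrates with its five-ring hemiketal)
Conditions: O2, TPP (0.2 mol %), white LED, Ac2O, pyridine, DMAP (cat.), CH2Cl2, 0 °C
Reagents that add atoms: dioxygen (as singlet oxygen), O=O
Why: A Schenck ene reaction occurs only at the trisubstituted alkene, and in situ Kornblum–DeLaMare dehydration of the secondary allylic hydroperoxide gives the isopropenyl ketone (C-1=O, C-9=C-10) in one pot (about 40–45 %, the tertiary hydroperoxide regioisomer is removed by chromatography) without touching the purchased C-4 stereocentre.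

**Step 2**
Reactants: 3, 2-butyne-1,4-diol; 4, vinylmagnesium chloride; 5, carbon dioxide
Product: 6, 3-(hydroxymethyl)-4-vinylfuran-2(5H)-one
Conditions: 4 (4.5 equiv), THF/toluene, reflux, 18 h; CO2 (g), −20 °C → rt; 2 M HCl
Reagents that add atoms: vinylmagnesium chloride, C=C[Mg]Cl; carbon dioxide, O=C=O
Why: Alkoxide-directed anti-carbomagnesiation places vinyl on C-7 and Mg on C-11 in a five-membered chelate, so carboxylation gives an acid cis to the C-6 CH2OH that lactonises on work-up and fixes the tetrasubstituted C-7=C-11 geometry.

**Step 3**
Reactants: 6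
Product: 7, (2-oxo-4-vinyl-2,5-dihydrofuran-3-yl)methyl acetate
Conditions: Ac2O, pyridine, DMAP (cat.), CH2Cl2, 0 °C
Reagents that add atoms: acetic anhydride, CC(=O)OC(C)=O
Why: Routine acylation installs the final C-13 acetate early, which also deactivates the C-13 C–H bonds toward the electrophilic H-abstractor used in step 5.

**Step 4**
Reactants: 7
Product: 8, (4-formyl-2-oxo-2,5-dihydrofuran-3-yl)methyl acetate (used crude)
Conditions: O3, CH2Cl2, −78 °C (Sudan III end point); PPh3
Reagents that add atoms: ozone, [O-][O+]=O
Why: Chemoselective ozonolysis cleaves the monosubstituted vinyl group far faster than the tetrasubstituted, doubly acceptor-substituted ring alkene, unveiling C-8 as the aldehyde.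

**Step 5 (key photochemical C-8–C-9 bond)**
Reactants: 8; 2 (1.5 equiv)
Product: 9, {4-[(7R)-7-hydroxy-3,7-dimethyl-4-oxonon-8-enoyl]-2-oxo-2,5-dihydrofuran-3-yl}methyl acetate (about 1:1 at C-10)
Conditions: (n-Bu4N)4W10O32 (4 mol %), MeCN (0.1 M), 390 nm LED, N2, 20 °C
Reagents that add atoms: none (8 and 2 combine with full atom economy)
Why: Proposed new method: excited decatungstate abstracts the formyl hydrogen of 8 (the only unhindered C–H not deactivated in either partner, since the O–CH2 groups are acyloxy-deactivated and 2 has no α-oxy C–H); the resulting σ-type α,β-unsaturated acyl radical cannot decarbonylate and adds as a nucleophile to the unsubstituted terminus C-9 of the vinyl ketone, and the tertiary α-keto radical is quenched by reduced decatungstate (SET/H+ or back-HAT) faster than 6-exo attack on the vinyl group, giving the 1,4-diketone with C-10 unselective (corrected in step 7); the closest known reaction type is decatungstate-photocatalysed hydroacylation (radical Stetter/Giese) of electron-poor alkenes with simple aliphatic or aromatic aldehydes, which has not been shown for a formylbutenolide or an unprotected hydroxy-enone coupling.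

**Step 6**
Reactants: 9
Product: 10, {4-[(7R)-7-hydroxy-3,7-dimethyl-4,8-dioxooctanoyl]-2-oxo-2,5-dihydrofuran-3-yl}methyl acetate (mainly as anomerising C-1 hemiketals)
Conditions: O3, CH2Cl2, −78 °C; PPh3
Reagents that add atoms: ozone, [O-][O+]=O
Why: Ozonolysis acts on the only electron-rich alkene left (the linalool vinyl group) and gives the C-5 aldehyde on the intact C-4 stereocentre, while the acylbutenolide alkene is too electron-poor to react.

**Step 7 (ring closure; sets C-1 and C-10)**
Reactants: 10
Product: 11, (1S,4R,5E,10R)-13-acetoxy-1-hydroxy-8-oxo-1,4-epoxygermacra-5,7(11)-dien-12,6-olide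
Conditions: i-Pr2NEt (2 equiv), n-Bu4NOAc (2 equiv), Ac2O (2 equiv), MeCN, 1 mM (syringe pump), 40 °C; then DBU (0.2 equiv), CH2Cl2, rt
Reagents that add atoms: none (net loss of H2O)
Why: Proposed new method: the butenolide γ-CH2 (C-6) is by far the most acidic site (2-oxidofuran dienolate), the freely anomerising C-4 OH/C-1 ketone hemiketal holds aldehyde and dienolate cis on a THF so only a nine-atom oxa-bridged loop must close, the aldolate is acetylated and lost by E1cB to give the only ring-compatible (E)-ylidene (C-4 cis to C-7), acetate as the sole nucleophile makes any ionisation of the 13-acetate degenerate, C-1 must be S because the oxide can only bridge cis to C-5, and DBU equilibrates C-10 through the ring-opened C-1 ketone to the predicted more stable 10R epimer (C-14 anti to C-2, flanked only by the two C-1 oxygens on the ether-bridge face; minor epimer recyclable); the closest known reaction type is the intermolecular Perkin/Knoevenagel-type vinylogous aldol condensation of 2(5H)-furanones with aldehydes to γ-ylidenebutenolides, which has not been used to close a medium ring.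

**Step 8**
Reactants: 11
Product: 12, (1S,4R,5E,10R)-13-acetoxy-1-methoxy-8-oxo-1,4-epoxygermacra-5,7(11)-dien-12,6-olide
Conditions: PPTS (10 mol %), MeOH, 3 Å MS, rt
Reagents that add atoms: methanol, CO
Why: Acid-catalysed hemiketal-to-ketal exchange proceeds through the bridgehead oxocarbenium ion, which MeOH can only attack from the exo face (retaining 1S), and this blocks ring opening so C-10 can no longer epimerise, while the conjugated C-8 ketone, acetate and enol lactone tolerate PPTS.

**Step 9 (sets C-8)**
Reactants: 12
Product: 13, (1S,4R,5E,8S,10R)-13-acetoxy-8-hydroxy-1-methoxy-1,4-epoxygermacra-5,7(11)-dien-12,6-olide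
Conditions: NaBH4, CeCl3·7H2O, MeOH/CH2Cl2, −78 °C
Reagents that add atoms: none
Why: In this Luche 1,2-reduction, hydride is expected to attack the face of the rigid dienone segment opposite the ether bridge and the C-14 methyl, giving the 8α (8S) alcohol cis-1,3 to C-14, while lactone, acetate and ketal are inert at −78 °C.

**Step 10**
Reactants: 13; 14, tiglic acid
Product: 15, Vernolide-B
Conditions: 14, 2,4,6-trichlorobenzoyl chloride, Et3N, toluene; then 13, DMAP, 0 °C → rt
Reagents that add atoms: tiglic acid, C/C=C(\C)C(=O)O
Why: Yamaguchi esterification acylates the hindered allylic C-8 alcohol with retention at C-8 and without E/Z scrambling, since the tiglate is the stable isomer.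

**Compound list**
1 | (R)-(−)-linalool | C=C[C@](C)(O)CCC=C(C)C | starting material
2 | (R)-6-hydroxy-2,6-dimethylocta-1,7-dien-3-one | C=C[C@](C)(O)CCC(=O)C(C)=C | intermediate
3 | 2-butyne-1,4-diol | OCC#CCO | starting material
4 | vinylmagnesium chloride | C=C[Mg]Cl | starting material
5 | carbon dioxide | O=C=O | starting material
6 | 3-(hydroxymethyl)-4-vinylfuran-2(5H)-one | C=CC1=C(CO)C(=O)OC1 | intermediate
7 | (2-oxo-4-vinyl-2,5-dihydrofuran-3-yl)methyl acetate | C=CC1=C(COC(C)=O)C(=O)OC1 | intermediate
8 | (4-formyl-2-oxo-2,5-dihydrofuran-3-yl)methyl acetate | O=CC1=C(COC(C)=O)C(=O)OC1 | intermediate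
9 | 1,4-diketone, vinyl carbinol (4R; C-10 mixture) | C=C[C@](C)(O)CCC(=O)C(C)CC(=O)C1=C(COC(C)=O)C(=O)OC1 | intermediate
10 | seco-aldehyde (4R; C-10 mixture) | O=C[C@](C)(O)CCC(=O)C(C)CC(=O)C1=C(COC(C)=O)C(=O)OC1 | intermediate
11 | macrocyclic 8-oxo 1-hemiketal (1S,4R,5E,10R) | O=C1C[C@@H](C)[C@]2(O)CC[C@](C)(/C=C3/OC(=O)C(COC(C)=O)=C31)O2 | intermediate
12 | 8-oxo 1-O-methyl ketal (1S,4R,5E,10R) | O=C1C[C@@H](C)[C@]2(OC)CC[C@](C)(/C=C3/OC(=O)C(COC(C)=O)=C31)O2 | intermediate
13 | 8α-hydroxy 1-O-methyl ketal 13-acetate (1S,4R,5E,8S,10R) | O[C@H]1C[C@@H](C)[C@]2(OC)CC[C@](C)(/C=C3/OC(=O)C(COC(C)=O)=C31)O2 | intermediate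
14 | tiglic acid | C/C=C(\C)C(=O)O | starting material
15 | Vernolide-B | C/C=C(\C)C(=O)O[C@H]1C[C@@H](C)[C@]2(OC)CC[C@](C)(/C=C3/OC(=O)C(COC(C)=O)=C31)O2 | target

**Totals**
Total steps: 10.
Longest linear sequence: 9 (3 → 6 → 7 → 8 → 9 → 10 → 11 → 12 → 13 → 15).

**Steps most likely to fail**
1. **Step 7 (proposed new ring closure).** Failure modes are oligomerisation, loss of the 13-acetate, or an unfavourable C-10 equilibrium. Fallback (known chemistry): install a C-6 diethyl phosphonate on 7 (NBS/hν, then P(OEt)3). Carry it through steps 4–6 and close the ring by an intramolecular Masamune–Roush Horner–Wadsworth–Emmons reaction (LiCl, DBU, high dilution).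
2. **Step 5 (proposed new photochemical hydroacylation).** Failure modes are sluggish HAT from the electron-poor formyl group or decomposition of 8. Fallback (known chemistry): Pinnick oxidation of 8 and conversion into the phenyl selenoester. The pre-formed acyl-radical precursor is then added to 2 in a thermal (TMS)3SiH/AIBN chain (acyl selenide Giese addition), at a cost of two extra steps.
3. **Step 9 (C-8 facial selectivity, which depends on the C-10 methyl).** If the 8β-alcohol dominates, esterify it directly with tiglic acid under Mitsunobu conditions (PPh3, DIAD). Inversion gives the 8α-tiglate and replaces step 10.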